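Slowness comes first: in the blue run, the same charge as dawn, L is still climbing, from 20% at 1.50 min to 30% at 4.00 min, so I take a reading at 6.0 min as one made on the way, not at the end.

| flask | J | Q | remark | time |
|---|---|---|---|---|
| blue | 0.050 M | 0.95 equiv | run made earlier |  |
| amber | 0.050 M | 0.47 equiv | run made earlier |  |
| teal | 0.050 M | 0.71 equiv | run made earlier |  |
| spring | 0.050 M (fed, over 5.0 min) | 0.950 equiv | all else is in the flask from the start; the feed brings no volume worth counting | 6.0 min |
| dawn | 0.050 M | 0.950 equiv | everything together at the start | 6.0 min |
| noon | 0.050 M (fed, over 80 s) | 0.950 equiv | all else is in the flask from the start; the feed brings no volume worth counting | 6.0 min |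
| summer | 0.050 M | 0.950 equiv (fed, over 5.0 min) | all else is in the flask from the start; the feed brings no volume worth counting | 6.0 min |

| run | time / min | L / % | D / % |
|---|---|---|---|
| blue | 0.250 | 3 | 0 |
| blue | 0.667 | 14 | 1 |
| blue | 1.50 | 20 | 5 |
| blue | 4.00 | 30 | 7 |
| amber | 1.50 | 11 | 0 |
| amber | 3.00 | 19 | 4 |
| amber | 5.00 | 22 | 2 |
| amber | 6.00 | 22 | 5 |
| teal | 0.500 | 6 | 0 |
| teal | 1.00 | 15 | 0 |
| teal | 2.50 | 19 | 7 |
| teal | 6.00 | 22 | 4 |

(standard deviation of a reading: 2 percentage points)

- steps under discussion: J <-> X; Q + L -> D; J + Q -> L; Q + Z -> D; J + Q -> Z

1. the best flask by share of L in L plus D; "all alike" if 1.5 percentage points covers them all (spring / dawn / noon / summer / all alike)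
2. share of L in L plus D at the end, spring
3. share of L in L plus D at the end, dawn
4. share of L in L plus D at the end, noon
5. share of L in L plus D at the end, summer

I read the blue table row by row. D trails L: 0% against 3%, then 1% against 14%, then 5% against 20%. Such a lag suggests that D comes from something already formed, at the price of a second Q. The last two rows give shares of 80.0% and 81.1%, but D there carries a scatter of 2 percentage points, so this flatness is weak evidence. If D is a second call on Q, the share (the selectivity) should sink the longer things have sat together.

A steady feed of 5.0 min gives its portions a mean stay of 3.50 min, the reading time less half the feed time. This contact time, the mean time the fed species has spent in the flask at the reading, is what I carry. Noon gets 5.33 min, and dawn, where nothing is fed, counts the full 6.0 min. So I expect dawn lowest, noon next, and spring and summer on top, level with each other, since their contact is shorter than noon's.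

The forecast names summer as best, with dawn 81%, noon 81.5%, spring 84% and summer 86%, and holds that “L + Q → D looks negligible”.

The flasks give dawn 71.0%, noon 72.3%, spring 74.4% and summer 78.2%, so summer is best, as forecast, with each share 7.8 points to 10 points under the forecast's.

    J ⇌ X (K = 1.30, k = 0.0970 min⁻¹)
    Q + L → D (k = 2.30 M⁻¹ min⁻¹)
    J + Q → L (k = 4.80 M⁻¹ min⁻¹)
    Q + Z → D (k = 4.50 M⁻¹ min⁻¹)
    J + Q → Z (k = 2.20 M⁻¹ min⁻¹)

Dawn, noon and summer fall in contact order: 71.0% at 6.0 min, 72.3% at 5.33 min, 78.2% at 3.50 min. Spring, with the same contact as summer, stands 3.8 points lower, so contact time does not separate those two. Now the neighbour: dawn read at 4.0 min, where contact equals the reading time. Setting spring aside, that lies between summer's 3.50 min and noon's 5.33 min, so its share should lie between 78.2% and 72.3%. Dawn at that reading holds L 29.0% against D 8.86%, a share of 76.6%.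

(All runs were computed on assumed constants; scatter was added.)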